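**Strategy.** Everything rests on cutting the adjacent C7–O and C8–O bonds (lignan numbering: hydroxylated bridgehead C8, benzylic C7 of the C7–O–C9'–C8'–C8 ring) back to the C7=C8 double bond of a 2-substituted cinnamyl alcohol. In one operation, titanium–tartrate epoxidation and opening of the epoxide at C7 by a tethered ester carbonyl set C8 and C7, make both C–O bonds and close that ring as its γ-lactone. The precursor is the (E)-allylic alcohol bearing a tert-butyl acetate arm on C8 and a silyl-protected guaiacyl group on C7. An alkoxide–enolate aldol, two ether closures and desilylation then finish the furofuran.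

Key step: step 5

Remark: atom labels follow lignan numbering (ring A = C7–O–C9'–C8'–C8, ring B = C7'–O–C9–C8–C8'), Ar = 3-methoxy-4-(triisopropylsilyloxy)phenyl, and L-(+)-diethyl tartrate is taken to give the 2S epoxide by the usual face rule for (E)-3-aryl allylic alcohols.

**Step 1**
Reactants: 1 vanillin; 2 triisopropylsilyl chloride
Product: 3 3-methoxy-4-(triisopropylsilyloxy)benzaldehyde (ArCHO)
Conditions: imidazole (2.2 equiv), DMF, rt
Reagents that add atoms: triisopropylsilyl chloride (compound 2), CC(C)[Si](Cl)(C(C)C)C(C)C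
Why: Imidazole-mediated O-silylation of the phenol; the triisopropylsilyl ether is preferred to the smaller tert-butyldimethylsilyl ether because it must survive NaH, LiN(iPr)2 and LiAlH4 and still leave with fluoride at the end.

**Step 2**
Reactants: 4 triethyl phosphonoacetate; 5 tert-butyl bromoacetate
Product: 6 4-tert-butyl 1-ethyl 2-(diethoxyphosphoryl)butanedioate (racemic)
Conditions: NaH (1.05 equiv), THF, 0 °C; then 5, 0 °C to rt
Reagents that add atoms: none
Why: SN2 C-alkylation of the sodium phosphonoacetate carbanion by the reactive α-bromo ester, which differentiates the two carboxyl groups (ethyl and tert-butyl) from the outset.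

**Step 3**
Reactants: 6 4-tert-butyl 1-ethyl 2-(diethoxyphosphoryl)butanedioate; 3 ArCHO
Product: 7 4-tert-butyl 1-ethyl (2E)-2-(Ar-methylidene)butanedioate
Conditions: NaH (1.1 equiv), THF, 0 °C; then 3, 0 °C to rt
Reagents that add atoms: none
Why: Horner–Wadsworth–Emmons olefination of an aromatic aldehyde with an α-substituted phosphonoacetate, which should favour the E alkylidene succinate (aryl trans to CO2Et, cis to the CH2CO2tBu arm); no stereocentre is formed.

**Step 4**
Reactants: 7 4-tert-butyl 1-ethyl (2E)-2-(Ar-methylidene)butanedioate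
Product: 8 tert-butyl (3E)-3-(hydroxymethyl)-4-Ar-but-3-enoate
Conditions: iBu2AlH (2.2 equiv), CH2Cl2, −78 °C; Rochelle salt work-up
Reagents that add atoms: none
Why: Chemoselective hydride reduction, in which iBu2AlH at −78 °C takes the conjugated ethyl ester through to the allylic alcohol much faster than it attacks the hindered tert-butyl ester, leaving the alkene geometry untouched.

**Step 5**
Reactants: 8 tert-butyl (3E)-3-(hydroxymethyl)-4-Ar-but-3-enoate
Product: 10 (4S,5R)-5-Ar-4-hydroxy-4-(hydroxymethyl)oxolan-2-one, via epoxy ester 9 (not isolated)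
Conditions: Ti(OiPr)4 (0.1 equiv), L-(+)-diethyl tartrate (0.12 equiv), tBuOOH (1.5 equiv, decane), 4 Å molecular sieves, CH2Cl2, −25 °C; then CSA (0.5 equiv), −25 to 0 °C
Reagents that add atoms: tert-butyl hydroperoxide, CC(C)(C)OO
Why: Sharpless (titanium–tartrate) epoxidation transfers the peroxide oxygen within the titanium-bound allylic alkoxide to one face of the C7=C8 bond; L-(+)-diethyl tartrate, which gives 2S,3S epoxides from (E)-3-aryl allylic alcohols such as cinnamyl alcohol, should give (2S,3S)-9, so the ligand fixes C8 and C7 together. On adding acid the ester carbonyl oxygen attacks benzylic C7 anti to the breaking C7–O bond and the tert-butoxy-lactonium ion loses isobutene; the closest known reactions are acid-induced lactonisation of β,γ-epoxy esters and the titanium-assisted C3 opening of 2,3-epoxy alcohols. The γ-lactone (lactone form of ring A) closes by a 5-endo epoxide opening at the distal carbon, since the 4-exo alternative would be a strained β-lactone. C8 keeps the oxygen placed by the catalyst (4S) and C7 is inverted (5R), so the E geometry of 8 becomes aryl cis to the tertiary hydroxyl. The step needs opening at C7 rather than C8 and inversion rather than a free cation: the p-silyloxyaryl group and five-ring closure secure the first, the tethered nucleophile and low temperature the second.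

**Step 6**
Reactants: 10 (4S,5R)-5-Ar-4-hydroxy-4-(hydroxymethyl)oxolan-2-one; 3 ArCHO
Product: 11 (3R,4S,5R)-5-Ar-4-hydroxy-3-[Ar(hydroxy)methyl]-4-(hydroxymethyl)oxolan-2-one (both carbinol epimers at C7')
Conditions: LiN(iPr)2 (3.1 equiv), THF, −78 °C; then 3 (1.3 equiv), −78 °C; AcOH quench at −78 °C
Reagents that add atoms: none
Why: Aldol addition of the trilithio alkoxide–enolate (a Fráter–Seebach-type β-oxido enolate, which resists β-elimination), in which the aldehyde should approach C8' on the face opposite both the C8 oxido group and the cis C7 aryl group, placing the new carbinol carbon cis to C9 (3R), while C7' is left uncontrolled because step 7 is stereoconvergent.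

**Step 7**
Reactants: 11 (3R,4S,5R)-5-Ar-4-hydroxy-3-[Ar(hydroxy)methyl]-4-(hydroxymethyl)oxolan-2-one
Product: 12 (3R,3aS,6S,6aR)-3,6-di-Ar-3a-hydroxytetrahydro-1H,3H-furo[3,4-c]furan-1-one
Conditions: CSA (0.1 equiv), 4 Å molecular sieves, CH2Cl2, 0 °C
Reagents that add atoms: none
Why: Acid-catalysed SN1 cyclodehydration closing ring B (5-exo capture of the p-silyloxybenzylic cation at C7' by the C9 hydroxyl), in which both carbinol epimers converge on one cation and allylic 1,3-strain (H8' eclipsing the quinoid ring) should place the aryl group exo, trans to C9' (7'S), while the less ionisable lactone C7–O bond stays intact under catalytic acid at 0 °C.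

**Step 8**
Reactants: 12 (3R,3aS,6S,6aR)-3,6-di-Ar-3a-hydroxytetrahydro-1H,3H-furo[3,4-c]furan-1-one
Product: 13 (3S,4R,5S)-5-Ar-3-[(R)-Ar(hydroxy)methyl]-4-(hydroxymethyl)oxolan-3-ol
Conditions: LiAlH4 (2.5 equiv), THF, 0 °C; Rochelle salt work-up
Reagents that add atoms: none
Why: Hydride reduction of the lactone to the 1,4-diol, which breaks only the acyl C9'–O bond so that C7 keeps its oxygen and configuration, the aryl silyl ethers and the benzylic ether being inert to LiAlH4 at 0 °C.

**Step 9**
Reactants: 13 (3S,4R,5S)-5-Ar-3-[(R)-Ar(hydroxy)methyl]-4-(hydroxymethyl)oxolan-3-ol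
Product: 15 (3R,3aS,6S,6aR)-3,6-di-Ar-tetrahydro-1H,3H-furo[3,4-c]furan-3a(4H)-ol (8-hydroxypinoresinol bis-triisopropylsilyl ether), via primary mesylate 14 (not isolated)
Conditions: MsCl (1.1 equiv), pyridine, CH2Cl2, −20 °C to rt
Reagents that add atoms: none
Why: Selective sulfonylation of the only primary hydroxyl followed by intramolecular Williamson-type 5-exo-tet displacement by the C7 hydroxyl (cyclodehydration of a 1,4-diol), which re-forms ring A as the C7–O–C9' ether without touching the C7–O bond, so C7 is retained, the tertiary hydroxyl being able to give only a strained oxetane.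

**Step 10**
Reactants: 15 8-hydroxypinoresinol bis-triisopropylsilyl ether
Product: 16 8-hydroxypinoresinol, (3R,3aS,6S,6aR)-3,6-bis(4-hydroxy-3-methoxyphenyl)tetrahydro-1H,3H-furo[3,4-c]furan-3a(4H)-ol
Conditions: Bu4NF (2.2 equiv), AcOH (2.2 equiv), THF, 0 °C
Reagents that add atoms: none
Why: Fluoride cleavage of the two aryl silyl ethers, buffered with acetic acid so that each phenoxide is protonated at once and cannot expel the benzylic ether oxygen as a quinone methide.

**Compound list**
1 | vanillin (4-hydroxy-3-methoxybenzaldehyde) | COc1cc(C=O)ccc1O | starting material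
2 | triisopropylsilyl chloride | CC(C)[Si](Cl)(C(C)C)C(C)C | starting material
3 | 3-methoxy-4-(triisopropylsilyloxy)benzaldehyde | COc1cc(C=O)ccc1O[Si](C(C)C)(C(C)C)C(C)C | intermediate
4 | triethyl phosphonoacetate | CCOC(=O)CP(=O)(OCC)OCC | starting material
5 | tert-butyl bromoacetate | CC(C)(C)OC(=O)CBr | starting material
6 | 4-tert-butyl 1-ethyl 2-(diethoxyphosphoryl)butanedioate (racemic) | CCOC(=O)C(CC(=O)OC(C)(C)C)P(=O)(OCC)OCC | intermediate
7 | 4-tert-butyl 1-ethyl (2E)-2-(Ar-methylidene)butanedioate | CCOC(=O)/C(CC(=O)OC(C)(C)C)=C/c1ccc(O[Si](C(C)C)(C(C)C)C(C)C)c(OC)c1 | intermediate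
8 | tert-butyl (3E)-3-(hydroxymethyl)-4-Ar-but-3-enoate | CC(C)(C)OC(=O)C/C(CO)=C\c1ccc(O[Si](C(C)C)(C(C)C)C(C)C)c(OC)c1 | intermediate
9 | tert-butyl 2-[(2S,3S)-3-Ar-2-(hydroxymethyl)oxiran-2-yl]acetate | CC(C)(C)OC(=O)C[C@@]1(CO)O[C@H]1c1ccc(O[Si](C(C)C)(C(C)C)C(C)C)c(OC)c1 | intermediate
10 | (4S,5R)-5-Ar-4-hydroxy-4-(hydroxymethyl)oxolan-2-one | OC[C@@]1(O)CC(=O)O[C@@H]1c1ccc(O[Si](C(C)C)(C(C)C)C(C)C)c(OC)c1 | intermediate
11 | (3R,4S,5R)-5-Ar-4-hydroxy-3-[Ar(hydroxy)methyl]-4-(hydroxymethyl)oxolan-2-one, both C7' carbinol epimers | OC[C@@]1(O)[C@@H](C(O)c2ccc(O[Si](C(C)C)(C(C)C)C(C)C)c(OC)c2)C(=O)O[C@@H]1c1ccc(O[Si](C(C)C)(C(C)C)C(C)C)c(OC)c1 | intermediate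
12 | (3R,3aS,6S,6aR)-3,6-di-Ar-3a-hydroxytetrahydro-1H,3H-furo[3,4-c]furan-1-one (lignan 7R,8S,7'S,8'R; 9'-oxo) | COc1cc([C@H]2OC[C@]3(O)[C@@H](c4ccc(O[Si](C(C)C)(C(C)C)C(C)C)c(OC)c4)OC(=O)[C@H]23)ccc1O[Si](C(C)C)(C(C)C)C(C)C | intermediate
13 | (3S,4R,5S)-5-Ar-3-[(R)-Ar(hydroxy)methyl]-4-(hydroxymethyl)oxolan-3-ol | OC[C@@H]1[C@@H](c2ccc(O[Si](C(C)C)(C(C)C)C(C)C)c(OC)c2)OC[C@]1(O)[C@H](O)c1ccc(O[Si](C(C)C)(C(C)C)C(C)C)c(OC)c1 | intermediate
14 | [(2S,3R,4S)-2-Ar-4-hydroxy-4-[(R)-Ar(hydroxy)methyl]oxolan-3-yl]methyl methanesulfonate | CS(=O)(=O)OC[C@@H]1[C@@H](c2ccc(O[Si](C(C)C)(C(C)C)C(C)C)c(OC)c2)OC[C@]1(O)[C@H](O)c1ccc(O[Si](C(C)C)(C(C)C)C(C)C)c(OC)c1 | intermediate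
15 | (3R,3aS,6S,6aR)-3,6-di-Ar-tetrahydro-1H,3H-furo[3,4-c]furan-3a(4H)-ol (8-hydroxypinoresinol bis-triisopropylsilyl ether) | COc1cc([C@H]2OC[C@]3(O)[C@@H](c4ccc(O[Si](C(C)C)(C(C)C)C(C)C)c(OC)c4)OC[C@H]23)ccc1O[Si](C(C)C)(C(C)C)C(C)C | intermediate
16 | 8-hydroxypinoresinol, (3R,3aS,6S,6aR)-3,6-bis(4-hydroxy-3-methoxyphenyl)tetrahydro-1H,3H-furo[3,4-c]furan-3a(4H)-ol (lignan 7R,8S,7'S,8'R) | COc1cc([C@H]2OC[C@]3(O)[C@@H](c4ccc(O)c(OC)c4)OC[C@H]23)ccc1O | target

**Count.** Total: 10 steps. Longest linear sequence: 9 steps (steps 1 and 3–10 from vanillin, or equally steps 2–10 from triethyl phosphonoacetate).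

**Steps most likely to fail**

Step 5. The electron-rich aryl epoxide may ionise on titanium before the ester captures it cleanly, which would cost inversion at C7 or divert the cation to isopropanol or tert-butanol. The chelating diol lactone may also stall turnover and erode facial selectivity. The fallback sets out from 8 and uses a metal-free Shi epoxidation, which tolerates free allylic alcohols: the enantiomer of the fructose-derived ketone (made from L-sorbose), KHSO5, K2CO3 buffer near pH 10.5, MeCN–dimethoxymethane–water, 0 °C. The enantiomeric ketone is chosen because the D-fructose ketone epoxidises (E)-1-phenylpropene on the opposite face. The basic medium leaves epoxy ester 9 intact, so it can be isolated and then lactonised in a separate flask with catalytic CSA in CH2Cl2 at −20 °C, returning to 10. This fallback makes no compound outside the list (F0).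

Step 6. The triply lithiated species may discriminate poorly between its faces, fail to enolise through aggregation, or break down by retro-aldol cleavage of the C8–C8' bond or acyl shift to the C9 alkoxide. The fallback sets out from 10, whose C8/C9 diol is tied up with 2,2-dimethoxypropane and catalytic CSA in acetone as the spiro-acetonide (5S,6R)-6-Ar-2,2-dimethyl-1,3,7-trioxaspiro[4.4]nonan-8-one F1. Its lithium enolate (LiN(SiMe3)2, THF, −78 °C) should add to 3 on the face away from the C7 aryl group to give the aldol (5S,6R,9R)-6-Ar-9-[Ar(hydroxy)methyl]-2,2-dimethyl-1,3,7-trioxaspiro[4.4]nonan-8-one F2. Aqueous acetic acid then removes the acetonide and the route is rejoined at 11.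

Step 7. The C7' cation lies β to the lactone carbonyl and may lose H8' to give the conjugated benzylidene lactone, may be captured without exo selectivity, or the acid may also ionise the lactone C7–O bond. The fallback sets out from 11 and removes the carbonyl first with LiAlH4 (THF, 0 °C), giving the pentaol (1R,2S,3R)-1,4-di-Ar-2,3-bis(hydroxymethyl)butane-1,2,4-triol F3 (C4 epimers). Catalytic CSA in CH2Cl2 at 0 °C should then close both tetrahydrofuran rings in one cyclodehydration of the kind used for 1,4-diaryl-2,3-bis(hydroxymethyl)butane-1,4-diols, each benzylic carbon being captured by the primary hydroxyl across the C8–C8' bond under the same allylic-strain control. This leads directly to 15; it gives up the C7 information of step 5 but keeps C8 and C8'.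

**Further compounds**
F0 | step 5 | none | none
F1 | step 6 | (5S,6R)-6-Ar-2,2-dimethyl-1,3,7-trioxaspiro[4.4]nonan-8-one | CC1(C)OC[C@@]2(O1)CC(=O)O[C@@H]2c1ccc(O[Si](C(C)C)(C(C)C)C(C)C)c(OC)c1
F2 | step 6 | (5S,6R,9R)-6-Ar-9-[Ar(hydroxy)methyl]-2,2-dimethyl-1,3,7-trioxaspiro[4.4]nonan-8-one, carbinol epimers | CC1(C)OC[C@@]2(O1)[C@@H](C(O)c3ccc(O[Si](C(C)C)(C(C)C)C(C)C)c(OC)c3)C(=O)O[C@@H]2c1ccc(O[Si](C(C)C)(C(C)C)C(C)C)c(OC)c1
F3 | step 7 | (1R,2S,3R)-1,4-di-Ar-2,3-bis(hydroxymethyl)butane-1,2,4-triol, C4 epimers | OC[C@H](C(O)c1ccc(O[Si](C(C)C)(C(C)C)C(C)C)c(OC)c1)[C@](O)(CO)[C@H](O)c1ccc(O[Si](C(C)C)(C(C)C)C(C)C)c(OC)c1
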